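**The question.** Time is what this flask is about: how much substrate has reacted by 50 min, and what is the pH then?

| flask | substrate | acid | remark | time |
|---|---|---|---|---|
| teal | 0.050 M | 0.075 mM | run made earlier |  |
| grey | 0.050 M | 0.30 mM | run made earlier |  |
| amber | 0.10 M | 0.15 mM | run made earlier |  |
| flask | 0.050 M | 0.150 mM |  | 50 min |

| run | time / min | substrate / % | target / % |
|---|---|---|---|
| teal | 2.50 | 88.5 | 10.5 |
| teal | 6.00 | 70.6 | 26.9 |
| teal | 12.0 | 47.8 | 43.4 |
| teal | 30.0 | 16.2 | 61.8 |
| grey | 2.50 | 82.1 | 17.3 |
| grey | 6.00 | 60.2 | 35.9 |
| grey | 12.0 | 34.9 | 55.1 |
| grey | 30.0 | 8.5 | 72.1 |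
| amber | 4.00 | 70.1 | 26.1 |
| amber | 10.0 | 39.9 | 45.0 |
| amber | 20.0 | 16.3 | 55.2 |
| amber | 30.0 | 8.1 | 58.1 |

(standard deviation of a reading: 0.3 percentage points)

- part of the substrate that has reacted at 50 min
- pH of the solution at 50 min

- acid is the free proton; pH is minus the decimal logarithm of its molar concentration
- percent here means substrate units held: one side product counts as two
- what is said of weak acid includes crystals
- crystals is a solid; its amount is given per volume of the solution
- what was read earlier has a scatter of 0.3 percentage points, one standard deviation
- steps thought possible: substrate + acid -> weak acid + acid + target; substrate + target -> side product; weak acid <-> conjugate base + acid; crystals <-> weak acid; substrate -> weak acid + target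

**The end.** In teal, the fraction of substrate left is still falling at the last reading, and grey's is too. So you can take the end state to be no substrate and ask how fast it is approached. The flask's acid charge is twice teal's and half grey's, so I place its fraction left at 30.0 min at the geometric mean of theirs, 11.7%.

**Late constant.** Between the last two readings, the logarithm of the substrate left falls at 0.0601 min⁻¹ in teal and 0.0785 min⁻¹ in grey. Their mean, 0.0693 min⁻¹, is the late constant: the fraction of the remaining substrate lost per minute late in these two runs. Used as a pseudo-first-order constant, it gives my estimate of 2.94% left in the flask at 50 min, so I reckon 97.1% reacted.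

**Weak link.** Neither teal nor grey has the flask's acid charge, but amber does, with twice the substrate. Its last interval reads 0.0699 min⁻¹, which from the same start gives an estimate of 2.89% left, so I keep my number. The readings hold no pH, so I commit to none.

**The forecast.** It says 96.7% reacted and pH 3.7, and its part reacted is slightly below mine. Its ground for the late slowing: “crystals form and pull the dissolved weak acid, and so the proton level, back down”.

**The result.** The flask gives 96.6% and pH 3.53, so the forecast held.

    substrate + acid → weak acid + acid + target (k = 2.30 M⁻¹ s⁻¹)
    substrate + target → side product (k = 0.00800 M⁻¹ s⁻¹)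
    weak acid ⇌ conjugate base + acid, settled at all times (K = 5.00 × 10⁻⁵ M)
    crystals ⇌ weak acid, rate k4*(cs4 - [weak acid]) while solid is left; crystals form when [weak acid] > cs4 (solubility = 0.810 mM, k = 0.0270 s⁻¹)
    substrate → weak acid + target (k = 1.30 × 10⁻⁴ s⁻¹)

The flask's acid goes from 215% of its charge at 25.0 min to 197% at 50.0 min. Starting from the 17.8% of substrate left at 25.0 min, the late constant 0.0693 min⁻¹ gives 3.15% at 50 min, and the flask has 3.4%.

**Earlier reading.** For the same flask read at 30 min, that start and constant give 12.6% left. The computed flask has 12.7% left, so 87.3% has reacted.

All runs come from a simulation with constants of no real substance; scatter was added.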